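A direct plan would take the finished flavonol skeleton from quercetin A1, brominate ring A at C6 and C8 to give 6,8-dibromoquercetin A2, and then exchange both bromides of A2 for methoxide by copper catalysis on the unprotected pentahydroxy compound.
Its weakest step would be the twofold bromide-to-methoxide exchange on A2: each C–Br lies between two oxido groups (hindered, very electron-rich), the free catechol and the 3-hydroxy-4-keto unit bind and reduce copper, hydrodebromination and methoxide attack on the pyranone compete, and this untested coupling is the last step.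
The bromination of free A1 to A2 would also be weak: Br2 can oxidise the ring B catechol and the C2=C3 enol as well as substitute ring A, and a polar polyphenol mixture is hard to purify.
As a whole the plan builds no ring and no C–C bond: both new C–O bonds are made at the two most hindered carbons of a finished, sensitive molecule, with no convergence and no way back.

**Retrosynthetic overview**
Ring C is cut at C4–C4a and at O1–C2, which gives a ring A resorcinol, 5-(benzyloxy)-4,6-dimethoxybenzene-1,3-diol, and a ring B aroylacetate that already carries O3. Both bonds form in one thermal [3+3] annulation.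
The feature used: ring A bears oxygen at C5, C6, C7, C8 and C8a and is symmetric about the C7–C4a axis (6-OMe/8-OMe and 5-OH/8a-OH are pairwise equivalent in the resorcinol). C4a is its only carbon without oxygen, so acylation and closure can give one isomer only.
The 6-OMe/7-O/8-OMe triad is bought as syringol. The two flanking oxygens are put on the simple protected arene at the start, so no methoxy group is made by coupling and nothing is done at C6 or C8 of a flavonol.
Ring order: A and B bought, C last. Four benzyl ethers (3-, 7-, 3'-, 4'-O) fall in one final hydrogenolysis, so no free catechol or flavonol meets bromine, copper or base.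

Key step: step 5

Assumption: the target has no stereocenter; the ring B ketoester made in step 4 is used as the racemate, and its only stereocenter becomes the sp2 carbon C3 in step 5.

**Step 1**
Reactants: 1 syringol (2,6-dimethoxyphenol)
Product: 2 syringol benzyl ether (2-(benzyloxy)-1,3-dimethoxybenzene)
Conditions: BnBr (1.1 equiv), K2CO3 (1.5 equiv), DMF, 60 °C
Reagents that add atoms: benzyl bromide, BrCc1ccccc1
Why: Williamson ether synthesis of an acidic, unhindered-at-oxygen phenoxide; the benzyl ether also turns the central oxygen into a twisted, weak donor, which steers step 2 away from C5.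

**Step 2**
Reactants: 2 syringol benzyl ether
Product: 3 dibromide (3-(benzyloxy)-1,5-dibromo-2,4-dimethoxybenzene)
Conditions: NBS (2.05 equiv), MeCN, 0 °C to rt, dark
Reagents that add atoms: N-bromosuccinimide, O=C1CCC(=O)N1Br
Why: Electrophilic aromatic bromination; each of the two carbons next to a methoxy group is ortho to one OMe and para to the other, whereas the carbon between them is meta to both, so the 4,6-dibromide of the 1,2,3-trialkoxybenzene should form as it does with 1,2,3-trimethoxybenzene.

**Step 3**
Reactants: 3 dibromide
Product: 4 ring A resorcinol (5-(benzyloxy)-4,6-dimethoxybenzene-1,3-diol)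
Conditions: Pd2(dba)3 (2 mol %), tBuXPhos (8 mol %), KOH (6 equiv), 1,4-dioxane/H2O (1:1), 100 °C, Ar; then degassed 1 M aq. HCl
Reagents that add atoms: potassium hydroxide, [K+].[OH-]
Why: Palladium-catalysed hydroxylation of aryl bromides with hydroxide (C–O cross-coupling: oxidative addition to zerovalent palladium, bromide–hydroxide exchange, reductive elimination from the bulky biarylphosphine complex); each C–Br has only one ortho substituent, and benzyl and methyl ethers are inert to hot aqueous KOH.

**Step 4**
Reactants: 5 3,4-bis(benzyloxy)benzoic acid; 6 ethyl 2-(benzyloxy)acetate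
Product: 8 ring B ketoester (ethyl 2-(benzyloxy)-3-[3,4-bis(benzyloxy)phenyl]-3-oxopropanoate; racemic), via acyl imidazolide 7 (not isolated)
Conditions: 5, CDI (1,1'-carbonyldiimidazole, 1.1 equiv), THF, rt, 1 h; added to 6 (2.2 equiv)/LiN(SiMe3)2 (2.3 equiv), THF, −78 °C to 0 °C; then 1 M aq. HCl
Reagents that add atoms: none
Why: Crossed Claisen condensation (C-acylation of a lithium ester enolate by a non-enolisable N-acylimidazole); the second equivalent of enolate deprotonates the product and so prevents double acylation, and the new stereocenter C2 forms as the racemate, which needs no control because it is lost in step 5.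

**Step 5**
Reactants: 4 ring A resorcinol; 8 ring B ketoester
Product: 11 tetra-O-benzyl flavonol (3,7-bis(benzyloxy)-2-[3,4-bis(benzyloxy)phenyl]-5-hydroxy-6,8-dimethoxy-4H-chromen-4-one), via aroylketene 9 (not isolated), via triketone 10 (not isolated)
Conditions: 4 (1.0 equiv), 8 (1.3 equiv), minimal Ph2O, Ar stream to sweep out EtOH and H2O, 200 °C (microwave or sand bath), 30 min
Reagents that add atoms: none
Why: On heating, the enol of 8 should lose ethanol to give the aroyl(benzyloxy)ketene 9, which acylates the phenol oxygens reversibly and the ring carbon C2 of 4 irreversibly to give triketone 10 (bond C4–C4a). An ortho hydroxyl of 10 then adds to the aroyl carbonyl (6-exo-trig) and loss of water closes ring C at O1–C2 as the aromatic 4-pyranone. The closest known reaction is the Mentzer thermal condensation of phloroglucinol with ethyl aroylacetates to 5,7-dihydroxyflavones, in which 2-substituted ketoesters give 3-substituted chromones. No stereocenter is formed, and the racemic carbon C2 of 8 becomes the sp2 carbon C3. The step needs chromone closure over coumarin closure and a single ring A regiochemistry: neutral conditions and the 2-benzyloxy substituent favour the acylketene path over Pechmann attack at the ketone, and 4 has one ring C–H (between its two equivalent hydroxyls), so only one constitutional isomer can form. The benzyl ethers carry no acidic or reducible site and should survive the short heating.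

**Step 6**
Reactants: 11 tetra-O-benzyl flavonol
Product: 12 3,5,7,3',4'-pentahydroxy-6,8-dimethoxyflavone (target)
Conditions: H2 (1 atm), 10% Pd/C, THF/MeOH (1:1), rt; filtered under Ar
Reagents that add atoms: none
Why: Catalytic hydrogenolysis of four O-benzyl ethers; the tetrasubstituted C2=C3 bond of the 4-pyranone and the two methyl ethers should not react at 1 atm, as in the debenzylation of benzylated quercetins.

**Compound list**

1 | syringol (2,6-dimethoxyphenol) | COc1cccc(OC)c1O | starting material
2 | syringol benzyl ether (2-(benzyloxy)-1,3-dimethoxybenzene) | COc1cccc(OC)c1OCc1ccccc1 | intermediate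
3 | 3-(benzyloxy)-1,5-dibromo-2,4-dimethoxybenzene | COc1c(Br)cc(Br)c(OC)c1OCc1ccccc1 | intermediate
4 | 5-(benzyloxy)-4,6-dimethoxybenzene-1,3-diol | COc1c(O)cc(O)c(OC)c1OCc1ccccc1 | intermediate
5 | 3,4-bis(benzyloxy)benzoic acid | OC(=O)c1ccc(OCc2ccccc2)c(OCc2ccccc2)c1 | starting material
6 | ethyl 2-(benzyloxy)acetate | CCOC(=O)COCc1ccccc1 | starting material
7 | [3,4-bis(benzyloxy)phenyl](1H-imidazol-1-yl)methanone | O=C(c1ccc(OCc2ccccc2)c(OCc2ccccc2)c1)n1ccnc1 | intermediate (not isolated)
8 | ethyl 2-(benzyloxy)-3-[3,4-bis(benzyloxy)phenyl]-3-oxopropanoate (racemic) | CCOC(=O)C(OCc1ccccc1)C(=O)c1ccc(OCc2ccccc2)c(OCc2ccccc2)c1 | intermediate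
9 | 2-(benzyloxy)-3-[3,4-bis(benzyloxy)phenyl]prop-1-ene-1,3-dione (aroylketene) | O=C=C(OCc1ccccc1)C(=O)c1ccc(OCc2ccccc2)c(OCc2ccccc2)c1 | intermediate (not isolated)
10 | 2-(benzyloxy)-1-[4-(benzyloxy)-2,6-dihydroxy-3,5-dimethoxyphenyl]-3-[3,4-bis(benzyloxy)phenyl]propane-1,3-dione (racemic) | COc1c(O)c(C(=O)C(OCc2ccccc2)C(=O)c2ccc(OCc3ccccc3)c(OCc3ccccc3)c2)c(O)c(OC)c1OCc1ccccc1 | intermediate (not isolated)
11 | 3,7-bis(benzyloxy)-2-[3,4-bis(benzyloxy)phenyl]-5-hydroxy-6,8-dimethoxy-4H-chromen-4-one | COc1c(OCc2ccccc2)c(OC)c2oc(-c3ccc(OCc4ccccc4)c(OCc4ccccc4)c3)c(OCc3ccccc3)c(=O)c2c1O | intermediate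
12 | 3,5,7,3',4'-pentahydroxy-6,8-dimethoxyflavone | COc1c(O)c(OC)c2oc(-c3ccc(O)c(O)c3)c(O)c(=O)c2c1O | target

**Step count**
Total steps: 6. Longest linear sequence: 5 (steps 1, 2, 3, 5, 6).

**Steps most likely to fail**

Step 5 (key step). At 200 °C benzyl groups may be lost or may migrate, an O-acylated intermediate may close through the ketone carbon to a 4-arylcoumarin, or the ketoester may fragment before it reaches the ring carbon. The fallback builds the same two bonds stepwise and cold; it sets out from 4 and comes back to the route at 11, by way of triketone 10. Houben–Hoesch acylation of 4 with benzyloxyacetonitrile (ZnCl2, HCl gas, Et2O, 0 °C; then water, 80 °C) would give the ketone 2-(benzyloxy)-1-[4-(benzyloxy)-2,6-dihydroxy-3,5-dimethoxyphenyl]ethan-1-one F1. Acid 5 would be converted with (COCl)2 and catalytic DMF in CH2Cl2 into 3,4-bis(benzyloxy)benzoyl chloride F2. F1 and F2 (1.05 equiv) in pyridine at 0 °C would give the monoester 5-(benzyloxy)-2-[(benzyloxy)acetyl]-3-hydroxy-4,6-dimethoxyphenyl 3,4-bis(benzyloxy)benzoate F3. Baker–Venkataraman rearrangement of F3 (LiN(SiMe3)2, THF, −20 °C) would give triketone 10, which NaOAc in AcOH at 80 °C should close to 11.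

Step 3. The second C–O coupling may stall on the bromophenoxide, hydrodebromination or diaryl ether formation may compete, and the resorcinol dianion may be oxidised by traces of air. The fallback makes the C–O bonds through boron; it sets out from 3 and returns at 4. Twofold Miyaura borylation (B2pin2, KOAc, Pd(dppf)Cl2, 1,4-dioxane, 90 °C) would give the bis(boronate) 2,2'-[5-(benzyloxy)-4,6-dimethoxy-1,3-phenylene]bis(4,4,5,5-tetramethyl-1,3,2-dioxaborolane) F4, and oxidation (NaBO3·4H2O, THF/H2O, rt) would give 4.

Step 4. Proton transfer from the product to the enolate, self-condensation of the glycolate ester or O-acylation of the enolate may erode the acylation. The fallback replaces the Claisen acylation by aldol addition and oxidation; it sets out from 6 and returns at 8. The lithium enolate of 6 (LiN(SiMe3)2, THF, −78 °C) would add to commercial 3,4-bis(benzyloxy)benzaldehyde to give the hydroxy ester ethyl 2-(benzyloxy)-3-[3,4-bis(benzyloxy)phenyl]-3-hydroxypropanoate F5 as a mixture of diastereomers, all of which Dess–Martin periodinane (CH2Cl2, NaHCO3, rt) should oxidise to 8.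

**Further compounds**

F1 | step 5 | 2-(benzyloxy)-1-[4-(benzyloxy)-2,6-dihydroxy-3,5-dimethoxyphenyl]ethan-1-one | COc1c(O)c(C(=O)COCc2ccccc2)c(O)c(OC)c1OCc1ccccc1
F2 | step 5 | 3,4-bis(benzyloxy)benzoyl chloride | O=C(Cl)c1ccc(OCc2ccccc2)c(OCc2ccccc2)c1
F3 | step 5 | 5-(benzyloxy)-2-[(benzyloxy)acetyl]-3-hydroxy-4,6-dimethoxyphenyl 3,4-bis(benzyloxy)benzoate | COc1c(O)c(C(=O)COCc2ccccc2)c(OC(=O)c2ccc(OCc3ccccc3)c(OCc3ccccc3)c2)c(OC)c1OCc1ccccc1
F4 | step 3 | 2,2'-[5-(benzyloxy)-4,6-dimethoxy-1,3-phenylene]bis(4,4,5,5-tetramethyl-1,3,2-dioxaborolane) | COc1c(B2OC(C)(C)C(C)(C)O2)cc(B2OC(C)(C)C(C)(C)O2)c(OC)c1OCc1ccccc1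
F5 | step 4 | ethyl 2-(benzyloxy)-3-[3,4-bis(benzyloxy)phenyl]-3-hydroxypropanoate (mixture of diastereomers) | CCOC(=O)C(OCc1ccccc1)C(O)c1ccc(OCc2ccccc2)c(OCc2ccccc2)c1
A1 | direct plan | quercetin (3,5,7,3',4'-pentahydroxyflavone) | O=c1c(O)c(-c2ccc(O)c(O)c2)oc2cc(O)cc(O)c12
A2 | direct plan | 6,8-dibromoquercetin | O=c1c(O)c(-c2ccc(O)c(O)c2)oc2c(Br)c(O)c(Br)c(O)c12
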